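The route cuts ring B of the drimane core at C6–C7 (drimane numbering). An exocyclic C5=C6 methylene on ring A, flanked by the quaternary carbons C4 and C10, serves as acceptor for a C7 radical held on C10 through C9 and the C8 ketone. In one operation a tin hydride mediated 6-endo closure forms C6–C7 and ring B, delivers the C5 hydrogen trans to the C10 methyl, and leaves C9 free to settle with its ester equatorial. The precursor is a γ-bromo β-keto ester on an enantioenriched methylenecyclohexane; its ketone is the latent C12 methylene and its ester the C11 carbinol that is finally acylated with 2,4-dihydroxycinnamic acid.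

Key step: step 8

Remarks on the chemistry (assumptions):
- Numbering: ring A = C1–C5 and C10, ring B = C5–C10, C11 on C9, C12 on C8, for all intermediates.
- The sense of induction of the palladium–phosphinooxazoline allylation is taken as (S)-ligand gives (S)-ketone, so the (R)-ligand is specified for (R)-4.
- The enantiomeric purity reached in step 2 should be high but may not be complete; if needed it is raised by recrystallization at a later solid intermediate (12 or 14).
- C9 of 10 and 11 lies between two carbonyl groups and is configurationally labile; both are carried as interconverting C9 epimers and listed under the epimer that maps onto 12.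
- The 2-hydroxycinnamate unit is photolabile (E/Z isomerization, then lactonization to the coumarin with loss of the alcohol), so steps 11–13 are run with exclusion of light.

Step 1
Reactants: 1 2,2,6-trimethylcyclohexanone; 2 allyl chloroformate
Product: 3 allyl 2,6,6-trimethylcyclohex-1-en-1-yl carbonate
Conditions: LiN(SiMe3)2, THF, 0 °C; then 2, −78 → 25 °C
Reagents that add atoms: none
Why: Only one α-carbon of 1 carries a hydrogen, so a single tetrasubstituted lithium enolate forms, and the hard chloroformate should acylate it on oxygen (enolate O-acylation), since C-acylation would have to build a quaternary centre beside a quaternary carbon.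

Step 2
Reactants: 3 allyl 2,6,6-trimethylcyclohex-1-en-1-yl carbonate
Product: 4 (2R)-2-allyl-2,6,6-trimethylcyclohexan-1-one
Conditions: Pd2(dba)3 (2.5 mol %), (R)-t-BuPHOX [(R)-4-tert-butyl-2-(2-diphenylphosphinophenyl)-4,5-dihydrooxazole] (6 mol %), THF, 25 °C
Reagents that add atoms: none
Why: Tsuji-type decarboxylative asymmetric allylic alkylation, in which zerovalent palladium ionizes the allyl carbonate, CO2 is lost and the regiospecifically formed enolate recombines with the π-allyl unit inside the chiral pocket of the P,N-ligand, which sets the quaternary centre (the future C10) as R.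

Step 3
Reactants: 4 (2R)-2-allyl-2,6,6-trimethylcyclohexan-1-one
Product: 6 (1R)-1-allyl-1,3,3-trimethyl-2-methylidenecyclohexane, via β-silyl carbinol 5 (not isolated)
Conditions: Me3SiCH2Li, THF/pentane, 0 → 25 °C; then aq. H2SO4, THF, 25 °C
Reagents that add atoms: (trimethylsilyl)methyllithium, [Li]C[Si](C)(C)C
Why: Peterson olefination, chosen because the ketone between two quaternary carbons has no α-hydrogen to lose to the organolithium and is more open to a small carbanion than to a phosphorus ylide, while the β-silyl carbinol can eliminate only to the exocyclic alkene, which cannot migrate into the ring.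

Step 4
Reactants: 6 (1R)-1-allyl-1,3,3-trimethyl-2-methylidenecyclohexane
Product: 7 2-[(1R)-1,3,3-trimethyl-2-methylidenecyclohexyl]acetaldehyde
Conditions: OsO4 (2 mol %), NaIO4 (4 equiv), 2,6-lutidine, dioxane/H2O (3:1), 25 °C
Reagents that add atoms: sodium periodate, [Na+].[O-]I(=O)(=O)=O (oxygen, passed on through catalytic OsO4, O=[Os](=O)(=O)=O)
Why: Lemieux–Johnson oxidation, in which the sterically demanding osmylation should take the open monosubstituted allyl alkene and leave the exocyclic methylene, buried between the quaternary C4 and C10, untouched, after which periodate cleaves the diol.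

Step 5
Reactants: 7 2-[(1R)-1,3,3-trimethyl-2-methylidenecyclohexyl]acetaldehyde
Product: 9 methyl 2-[(1R)-1,3,3-trimethyl-2-methylidenecyclohexyl]acetate, via carboxylic acid 8 (not isolated)
Conditions: NaClO2, NaH2PO4, 2-methyl-2-butene, t-BuOH/H2O, 0 → 25 °C; then MeI, K2CO3, DMF, 25 °C
Reagents that add atoms: sodium chlorite, [Na+].[O-]Cl=O; iodomethane, CI
Why: Pinnick oxidation with a hypochlorite scavenger spares the alkene, and immediate carboxylate alkylation (SN2 on MeI) under basic conditions avoids storing an acid that could lactonize onto C5 under acid.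

Step 6
Reactants: 9 methyl 2-[(1R)-1,3,3-trimethyl-2-methylidenecyclohexyl]acetate
Product: 10 methyl (2R)-4-chloro-3-oxo-2-[(1R)-1,3,3-trimethyl-2-methylidenecyclohexyl]butanoate
Conditions: LiN(i-Pr)2, THF, −78 °C; ClCH2C(O)N(OMe)Me, −78 → −30 °C; cold 1 M HCl
Reagents that add atoms: 2-chloro-N-methoxy-N-methylacetamide, ClCC(=O)N(C)OC
Why: Claisen-type acylation of an ester enolate with a Weinreb amide, whose chelated tetrahedral adduct should persist until the quench so that the acidic product never meets unreacted enolate, and which installs the C8 ketone and the C7 halide together without any electrophilic halogenation near the alkene.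

Step 7
Reactants: 10 methyl (2R)-4-chloro-3-oxo-2-[(1R)-1,3,3-trimethyl-2-methylidenecyclohexyl]butanoate
Product: 11 methyl (2R)-4-bromo-3-oxo-2-[(1R)-1,3,3-trimethyl-2-methylidenecyclohexyl]butanoate
Conditions: LiBr (10 equiv), acetone, 25 °C, dark
Reagents that add atoms: lithium bromide, [Li+].[Br-]
Why: Finkelstein halide exchange by SN2 at the carbonyl-activated primary C7, driven by the excess of bromide, gives the better radical precursor under neutral conditions that leave the alkene and the labile C9 alone.

Step 8
Reactants: 11 methyl (2R)-4-bromo-3-oxo-2-[(1R)-1,3,3-trimethyl-2-methylidenecyclohexyl]butanoate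
Product: 12 methyl 8-oxo-12-nordriman-11-oate [methyl (1R,4aS,8aS)-5,5,8a-trimethyl-2-oxodecahydronaphthalene-1-carboxylate]
Conditions: Bu3SnH (1.3 equiv), AIBN (0.15 equiv), PhH (0.01 M), 80 °C, syringe-pump addition over 6 h; aq. KF; then DBU (cat.), CH2Cl2, 25 °C
Reagents that add atoms: none
Why: Bu3Sn• abstracts bromine from C7 of 11, and the electrophilic α-keto radical adds to C6, the unsubstituted terminus of the electron-rich exocyclic C5=C6 alkene, so that C6–C7 forms and the tertiary C5 radical then takes hydrogen from Bu3SnH, which carries the chain. The closest known reaction type is the tin hydride mediated cyclization of 2-oxohex-5-enyl (α-carbonyl) radicals onto 1,1-disubstituted alkenes. Ring B closes in the 6-endo-trig mode, because the 5-exo alternative would have to bond to C5 between the quaternary C4 and C10 and would leave a primary radical, and the planar radical–carbonyl unit inside the forming ring further disfavours the smaller ring. C5 is controlled by C10: the ring-fusion radical is shielded on its β face by the axial C10 methyl and the syn-axial C4 methyl, so hydrogen should arrive on the α face and give the trans-decalin, while the labile C9 is settled by enolization (DBU) with its ester equatorial. The selectivity the step needs is ring closure ahead of simple reduction of the C7 radical; it is secured by the polarity match of radical and alkene, by the quaternary C10 that holds C7 beside C6 and leaves no allylic hydrogen to abstract, and by a low stationary Bu3SnH concentration.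

Step 9
Reactants: 12 methyl 8-oxo-12-nordriman-11-oate
Product: 13 methyl albicanate [methyl (1S,4aS,8aS)-5,5,8a-trimethyl-2-methylidenedecahydronaphthalene-1-carboxylate]
Conditions: Zn, CH2Br2, TiCl4 (reagent preformed in THF, −40 → 5 °C); 12, CH2Cl2, 0 → 25 °C
Reagents that add atoms: dibromomethane, BrCBr
Why: Takai–Lombardo methylenation, whose non-basic titanium methylene reagent attacks the ketone but not the ester and does not enolize the β-keto ester, so the C9 configuration should be kept.

Step 10
Reactants: 13 methyl albicanate
Product: 14 (+)-albicanol {[(1S,4aS,8aS)-5,5,8a-trimethyl-2-methylidenedecahydronaphthalen-1-yl]methanol}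
Conditions: LiAlH4, Et2O, 0 °C; aqueous work-up
Reagents that add atoms: none
Why: Hydride reduction of the ester to the primary alcohol at low temperature is faster than deprotonation at C9, so neither epimerization nor conjugation of the exocyclic alkene is expected.

Step 11
Reactants: 15 (E)-2,4-dihydroxycinnamic acid
Product: 17 (E)-3-[2,4-bis(tert-butyldimethylsilyloxy)phenyl]prop-2-enoic acid, via tris-silyl derivative 16 (not isolated)
Conditions: t-BuMe2SiCl (3.5 equiv), imidazole, DMF, 25 °C; then AcOH/THF/H2O (3:1:1), 25 °C, dark
Reagents that add atoms: tert-butyldimethylsilyl chloride, CC(C)(C)[Si](C)(C)Cl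
Why: Exhaustive silylation followed by selective hydrolysis works because a silyl ester is far more labile to aqueous acid than an aryl silyl ether, which frees the acid and leaves both phenols masked.

Step 12
Reactants: 14 (+)-albicanol; 17 (E)-3-[2,4-bis(tert-butyldimethylsilyloxy)phenyl]prop-2-enoic acid
Product: 18 (1S,4aS,8aS)-albicanyl (E)-2,4-bis(tert-butyldimethylsilyloxy)cinnamate
Conditions: DCC, DMAP (0.3 equiv), CH2Cl2, 0 → 25 °C, dark
Reagents that add atoms: none
Why: Steglich esterification acylates the hindered primary alcohol on oxygen through the acylpyridinium, so no substitution at C11 is needed and C9 and the alkene geometry are untouched.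

Step 13
Reactants: 18 (1S,4aS,8aS)-albicanyl (E)-2,4-bis(tert-butyldimethylsilyloxy)cinnamate
Product: 19 (1S,4aS,8aS)-albicanyl (E)-2,4-dihydroxycinnamate (target)
Conditions: Bu4NF (2.4 equiv), AcOH (2.4 equiv), THF, 0 °C, dark
Reagents that add atoms: none
Why: Fluoride-driven desilylation cleaves aryl silyl ethers readily, and the acetic acid buffer keeps the phenoxides protonated so that the cinnamate ester and the exocyclic alkene should survive.

Compound list
1 | 2,2,6-trimethylcyclohexanone | CC1CCCC(C)(C)C1=O | starting material
2 | allyl chloroformate | C=CCOC(=O)Cl | starting material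
3 | allyl 2,6,6-trimethylcyclohex-1-en-1-yl carbonate | C=CCOC(=O)OC1=C(C)CCCC1(C)C | intermediate
4 | (2R)-2-allyl-2,6,6-trimethylcyclohexan-1-one | C=CC[C@@]1(C)CCCC(C)(C)C1=O | intermediate
5 | (2R)-2-allyl-2,6,6-trimethyl-1-[(trimethylsilyl)methyl]cyclohexan-1-ol (carbinol carbon of either configuration) | C=CC[C@@]1(C)CCCC(C)(C)C1(O)C[Si](C)(C)C | intermediate (not isolated)
6 | (1R)-1-allyl-1,3,3-trimethyl-2-methylidenecyclohexane | C=CC[C@@]1(C)CCCC(C)(C)C1=C | intermediate
7 | 2-[(1R)-1,3,3-trimethyl-2-methylidenecyclohexyl]acetaldehyde | O=CC[C@@]1(C)CCCC(C)(C)C1=C | intermediate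
8 | 2-[(1R)-1,3,3-trimethyl-2-methylidenecyclohexyl]acetic acid | OC(=O)C[C@@]1(C)CCCC(C)(C)C1=C | intermediate (not isolated)
9 | methyl 2-[(1R)-1,3,3-trimethyl-2-methylidenecyclohexyl]acetate | COC(=O)C[C@@]1(C)CCCC(C)(C)C1=C | intermediate
10 | methyl (2R)-4-chloro-3-oxo-2-[(1R)-1,3,3-trimethyl-2-methylidenecyclohexyl]butanoate (C9 labile) | ClCC(=O)[C@H](C(=O)OC)[C@@]1(C)CCCC(C)(C)C1=C | intermediate
11 | methyl (2R)-4-bromo-3-oxo-2-[(1R)-1,3,3-trimethyl-2-methylidenecyclohexyl]butanoate (C9 labile; key-step precursor) | BrCC(=O)[C@H](C(=O)OC)[C@@]1(C)CCCC(C)(C)C1=C | intermediate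
12 | methyl 8-oxo-12-nordriman-11-oate [methyl (1R,4aS,8aS)-5,5,8a-trimethyl-2-oxodecahydronaphthalene-1-carboxylate] | O=C1CC[C@H]2C(C)(C)CCC[C@]2(C)[C@H]1C(=O)OC | intermediate
13 | methyl albicanate [methyl (1S,4aS,8aS)-5,5,8a-trimethyl-2-methylidenedecahydronaphthalene-1-carboxylate] | C=C1CC[C@H]2C(C)(C)CCC[C@]2(C)[C@H]1C(=O)OC | intermediate
14 | (+)-albicanol {[(1S,4aS,8aS)-5,5,8a-trimethyl-2-methylidenedecahydronaphthalen-1-yl]methanol} | C=C1CC[C@H]2C(C)(C)CCC[C@]2(C)[C@H]1CO | intermediate
15 | (E)-2,4-dihydroxycinnamic acid | O=C(O)/C=C/c1ccc(O)cc1O | starting material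
16 | tert-butyldimethylsilyl (E)-3-[2,4-bis(tert-butyldimethylsilyloxy)phenyl]prop-2-enoate | CC(C)(C)[Si](C)(C)OC(=O)/C=C/c1ccc(O[Si](C)(C)C(C)(C)C)cc1O[Si](C)(C)C(C)(C)C | intermediate (not isolated)
17 | (E)-3-[2,4-bis(tert-butyldimethylsilyloxy)phenyl]prop-2-enoic acid | OC(=O)/C=C/c1ccc(O[Si](C)(C)C(C)(C)C)cc1O[Si](C)(C)C(C)(C)C | intermediate
18 | (1S,4aS,8aS)-albicanyl (E)-2,4-bis(tert-butyldimethylsilyloxy)cinnamate | C=C1CC[C@H]2C(C)(C)CCC[C@]2(C)[C@H]1COC(=O)/C=C/c1ccc(O[Si](C)(C)C(C)(C)C)cc1O[Si](C)(C)C(C)(C)C | intermediate
19 | (1S,4aS,8aS)-albicanyl (E)-2,4-dihydroxycinnamate | C=C1CC[C@H]2C(C)(C)CCC[C@]2(C)[C@H]1COC(=O)/C=C/c1ccc(O)cc1O | target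

Total step count: 13. Longest linear sequence: 12 steps (steps 1–10, 12 and 13); step 11 prepares the protected acid on a side branch.

Steps most likely to fail

Step 8. Hydrogen transfer from Bu3SnH to the open-chain C7 radical may outrun ring closure and give simple debromination, and prolonged heating may let the bromo keto ester close by O-alkylation instead. The fallback separates ring closure from hydrogen delivery. It sets out from 11: NaI in acetone should give methyl (2R)-4-iodo-3-oxo-2-[(1R)-1,3,3-trimethyl-2-methylidenecyclohexyl]butanoate F1. Irradiation of F1 with catalytic (Bu3Sn)2 in benzene runs the closure as an iodine-atom-transfer chain with no hydride present, so the C7 radical can only cyclize or recapture iodine. This should give methyl 5-iodo-8-oxo-12-nordriman-11-oate F2. Bu3SnH and AIBN added to the same flask then reduce the C5–I bond through the same tertiary radical, and the route is rejoined at 12.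

Step 6. The hindered enolate may act as a base toward the chloroacetamide or displace chloride instead of adding to the carbonyl, or the tetrahedral adduct may collapse early so that proton transfer stalls conversion. The fallback replaces acylation by addition to an aldehyde followed by oxidation. It sets out from 9: the same lithium enolate is added at −78 °C to anhydrous chloroacetaldehyde, whose aldolate is not acidic, to give methyl 4-chloro-3-hydroxy-2-[(1R)-1,3,3-trimethyl-2-methylidenecyclohexyl]butanoate F3. Dess–Martin periodinane buffered with NaHCO3 in CH2Cl2 then oxidizes F3, and the route is rejoined at 10.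

Step 4. The osmylation may not discriminate well enough between the two alkenes, leading to oxidation at the exocyclic methylene. The fallback cleaves the allyl group while it is the only alkene. It sets out from 4: ozonolysis (O3, CH2Cl2, −78 °C; PPh3) should give 2-[(1R)-1,3,3-trimethyl-2-oxocyclohexyl]acetaldehyde F4. Ethylene glycol with pyridinium p-toluenesulfonate acetalizes only the aldehyde, the flanked ketone being too hindered, to give (2R)-2-(1,3-dioxolan-2-ylmethyl)-2,6,6-trimethylcyclohexan-1-one F5. Me3SiCH2Li adds to give (2R)-2-(1,3-dioxolan-2-ylmethyl)-2,6,6-trimethyl-1-[(trimethylsilyl)methyl]cyclohexan-1-ol F6. KH in THF eliminates F6 to 2-{[(1R)-1,3,3-trimethyl-2-methylidenecyclohexyl]methyl}-1,3-dioxolane F7. Mild aqueous acid (pyridinium p-toluenesulfonate, acetone/H2O) unmasks the aldehyde, and the route is rejoined at 7.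

Further compounds
F1 | step 8 | methyl (2R)-4-iodo-3-oxo-2-[(1R)-1,3,3-trimethyl-2-methylidenecyclohexyl]butanoate | ICC(=O)[C@H](C(=O)OC)[C@@]1(C)CCCC(C)(C)C1=C
F2 | step 8 | methyl 5-iodo-8-oxo-12-nordriman-11-oate (C5 configuration open) | O=C1CCC2(I)C(C)(C)CCC[C@]2(C)[C@H]1C(=O)OC
F3 | step 6 | methyl 4-chloro-3-hydroxy-2-[(1R)-1,3,3-trimethyl-2-methylidenecyclohexyl]butanoate (mixture of diastereomers at C2 and C3) | ClCC(O)C(C(=O)OC)[C@@]1(C)CCCC(C)(C)C1=C
F4 | step 4 | 2-[(1R)-1,3,3-trimethyl-2-oxocyclohexyl]acetaldehyde | O=CC[C@@]1(C)CCCC(C)(C)C1=O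
F5 | step 4 | (2R)-2-(1,3-dioxolan-2-ylmethyl)-2,6,6-trimethylcyclohexan-1-one | O1CCOC1C[C@@]1(C)CCCC(C)(C)C1=O
F6 | step 4 | (2R)-2-(1,3-dioxolan-2-ylmethyl)-2,6,6-trimethyl-1-[(trimethylsilyl)methyl]cyclohexan-1-ol (carbinol carbon of either configuration) | O1CCOC1C[C@@]1(C)CCCC(C)(C)C1(O)C[Si](C)(C)C
F7 | step 4 | 2-{[(1R)-1,3,3-trimethyl-2-methylidenecyclohexyl]methyl}-1,3-dioxolane | O1CCOC1C[C@@]1(C)CCCC(C)(C)C1=C
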